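**Plan**
- Retrosynthesis: after removal of the silyl ether and the acetonide, the pyranone (ring B) is cut at O1–C2 and at C3=C4, which leads to a 4-alkoxy-2,6-dihydroxybenzaldehyde and Ph3P=C=C=O. The ArO–C1′ ether is cut next, then C5′–C6′, then C7′–CH3 (with C6′–I) and C7′–C8′.
- Enabling feature: benzene ring A carries OH at C5 and the ether oxygen at C7. In the aldehyde the two hydroxyls, on the carbons that become C5 and C8a, are exchanged by the mirror plane through C1 and C4, so ring B closed through either oxygen gives the same coumarin.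
- Forward: C6′–C11′ is built from methyl 3,4-O-isopropylidene-L-threonate (epoxide, alkyne, (E)-iodoalkene) and C1′–C5′ from (E)-3-methylpent-2-en-4-yn-1-ol. The two are joined by hydroboration and Suzuki coupling, the chain is attached to the para oxygen of 2,4,6-trihydroxybenzaldehyde, ring B (the only ring made) is closed, and the triol is released.
- Stereochemistry: C9′ (S) and C10′ (R) are C3 and C2 of L-threonate and never become reacting centres. 2′E is bought with the enynol; 6′E comes from syn carboalumination and a stereoretentive coupling.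

Key step: step 13

Remark: side-chain atoms are numbered C1′ (OCH2) to C11′ (the carbinol carbon with two methyl groups); the threonate ester, the degradation product of L-ascorbic acid, and the (E)-enynol are taken as purchased single isomers.

**Step 1**
Reactants: 1 methyl 3,4-O-isopropylidene-L-threonate
Product: 2 (1R)-1-[(4S)-2,2-dimethyl-1,3-dioxolan-4-yl]-2-methylpropane-1,2-diol
Conditions: MeMgBr (3.5 equiv), THF, 0 → 25 °C; aq. work-up
Reagents that add atoms: methylmagnesium bromide, C[Mg]Br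
Why: Twofold Grignard addition to the ester (through the methyl ketone) creates the C11′ carbinol with both methyl groups, and because the α-hydroxyl is deprotonated first the C10′ centre cannot enolise and keeps its R configuration.

**Step 2**
Reactants: 2 (1R)-1-[(4S)-2,2-dimethyl-1,3-dioxolan-4-yl]-2-methylpropane-1,2-diol
Product: 3 (4R)-4-[(4S)-2,2-dimethyl-1,3-dioxolan-4-yl]-2,2,5,5-tetramethyl-1,3-dioxolane
Conditions: 2,2-dimethoxypropane, PPTS (cat.), CH2Cl2, 25 °C
Reagents that add atoms: 2,2-dimethoxypropane, COC(C)(C)OC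
Why: Acid-catalysed transketalisation closes the second dioxolane over the secondary and tertiary hydroxyls, the bis-dioxolane being the thermodynamic product for a threo 1,2,3,4-tetraol.

**Step 3**
Reactants: 3 (4R)-4-[(4S)-2,2-dimethyl-1,3-dioxolan-4-yl]-2,2,5,5-tetramethyl-1,3-dioxolane
Product: 4 (1S)-1-[(4R)-2,2,5,5-tetramethyl-1,3-dioxolan-4-yl]ethane-1,2-diol
Conditions: AcOH–H2O (4:1), 25 °C
Reagents that add atoms: none
Why: Regioselective acetal hydrolysis, in which the monosubstituted terminal dioxolane is opened and trapped by water much faster than the 4,4,5-trisubstituted ring (gem-dimethyl substitution favours reclosure), so only the C8′/C9′ diol is released and no stereocentre is touched.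

**Step 4**
Reactants: 4 (1S)-1-[(4R)-2,2,5,5-tetramethyl-1,3-dioxolan-4-yl]ethane-1,2-diol
Product: 6 (4R)-2,2,5,5-tetramethyl-4-[(2S)-oxiran-2-yl]-1,3-dioxolane, via primary arenesulfonate 5 (not isolated)
Conditions: NaH (2.2 equiv), THF, 0 °C; then 1-(2,4,6-triisopropylbenzenesulfonyl)imidazole, 0 → 25 °C
Reagents that add atoms: none
Why: One-pot epoxide synthesis from a 1,2-diol, in which the less hindered primary alkoxide is sulfonylated and the neighbouring C9′ alkoxide displaces the sulfonate in a 3-exo-tet Williamson closure, so C9′ reacts only through its oxygen and stays S.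

**Step 5**
Reactants: 6 (4R)-2,2,5,5-tetramethyl-4-[(2S)-oxiran-2-yl]-1,3-dioxolane
Product: 7 (1S)-1-[(4R)-2,2,5,5-tetramethyl-1,3-dioxolan-4-yl]but-3-yn-1-ol
Conditions: LiC≡CH·H2NCH2CH2NH2, DMSO, 25 °C; then H2O
Reagents that add atoms: lithium acetylide–ethylenediamine complex, [Li]C#C.NCCN
Why: SN2 opening of the terminal epoxide by the acetylide at the unsubstituted carbon C8′ forms the C7′–C8′ bond and leaves the C9′–O bond, and hence the configuration, untouched.

**Step 6**
Reactants: 7 (1S)-1-[(4R)-2,2,5,5-tetramethyl-1,3-dioxolan-4-yl]but-3-yn-1-ol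
Product: 8 tert-butyl(dimethyl){[(1S)-1-[(4R)-2,2,5,5-tetramethyl-1,3-dioxolan-4-yl]but-3-yn-1-yl]oxy}silane
Conditions: TBSOTf, 2,6-lutidine, CH2Cl2, −78 → 0 °C
Reagents that add atoms: tert-butyldimethylsilyl trifluoromethanesulfonate, CC(C)(C)[Si](C)(C)OS(=O)(=O)C(F)(F)F
Why: Silylation of the hindered secondary alcohol with a silyl triflate and a non-nucleophilic base is a standard protection that masks C9′–OH for the organometallic steps and for the ylide annulation.

**Step 7**
Reactants: 8 tert-butyl(dimethyl){[(1S)-1-[(4R)-2,2,5,5-tetramethyl-1,3-dioxolan-4-yl]but-3-yn-1-yl]oxy}silane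
Product: 10 tert-butyl{[(1S,3E)-4-iodo-3-methyl-1-[(4R)-2,2,5,5-tetramethyl-1,3-dioxolan-4-yl]but-3-en-1-yl]oxy}dimethylsilane, via alkenylalane 9 (not isolated)
Conditions: AlMe3 (3 equiv), Cp2ZrCl2 (0.5 equiv), H2O (1.5 equiv), CH2Cl2, −25 → 0 °C; then I2, THF, −25 °C
Reagents that add atoms: trimethylaluminium, C[Al](C)C; iodine, II
Why: Zirconium-catalysed Negishi carboalumination (water-accelerated variant, mild enough for the dioxolane) adds CH3 and Al syn across the terminal alkyne with aluminium on the terminal carbon, and iodinolysis with retention gives the (E)-iodoalkene that fixes the later 6′E geometry.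

**Step 8**
Reactants: 11 (2E)-3-methylpent-2-en-4-yn-1-ol
Product: 12 (2E)-3-methylpenta-2,4-dien-1-ol
Conditions: Zn dust activated with Cu(OAc)2 and AgNO3, MeOH–H2O (1:1), 40 °C
Reagents that add atoms: none
Why: Semi-reduction of a conjugated alkyne with Zn(Cu/Ag) in a protic medium stops cleanly at the alkene and does not touch the 2E trisubstituted double bond.

**Step 9**
Reactants: 12 (2E)-3-methylpenta-2,4-dien-1-ol
Product: 13 triethyl{[(2E)-3-methylpenta-2,4-dien-1-yl]oxy}silane
Conditions: TESCl, imidazole, CH2Cl2, 0 °C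
Reagents that add atoms: chlorotriethylsilane, CC[Si](Cl)(CC)CC
Why: Standard silylation of a primary allylic alcohol gives an ether that tolerates borane and aqueous base and can later be removed in the presence of the TBS ether.

**Step 10**
Reactants: 13 triethyl{[(2E)-3-methylpenta-2,4-dien-1-yl]oxy}silane; 10 tert-butyl{[(1S,3E)-4-iodo-3-methyl-1-[(4R)-2,2,5,5-tetramethyl-1,3-dioxolan-4-yl]but-3-en-1-yl]oxy}dimethylsilane
Product: 15 tert-butyl{[(1S,3E,7E)-3,7-dimethyl-1-[(4R)-2,2,5,5-tetramethyl-1,3-dioxolan-4-yl]-9-(triethylsilyloxy)nona-3,7-dien-1-yl]oxy}dimethylsilane, via alkylborane 14 (not isolated)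
Conditions: 9-BBN-H, THF, 0 → 25 °C; then 10, Pd(dppf)Cl2 (5 mol %), AsPh3, Cs2CO3, DMF–THF–H2O, 25 °C
Reagents that add atoms: none
Why: 9-BBN hydroborates only the monosubstituted vinyl terminus of the diene in the anti-Markovnikov sense, and the primary alkylborane undergoes B-alkyl Suzuki–Miyaura coupling with the iodoalkene with retention of its geometry, which forms C5′–C6′ and completes the 2′E,6′E chain.

**Step 11**
Reactants: 15 tert-butyl{[(1S,3E,7E)-3,7-dimethyl-1-[(4R)-2,2,5,5-tetramethyl-1,3-dioxolan-4-yl]-9-(triethylsilyloxy)nona-3,7-dien-1-yl]oxy}dimethylsilane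
Product: 16 (2E,6E,9S)-9-{[tert-butyl(dimethyl)silyl]oxy}-3,7-dimethyl-9-[(4R)-2,2,5,5-tetramethyl-1,3-dioxolan-4-yl]nona-2,6-dien-1-ol
Conditions: PPTS (0.1 equiv), MeOH–CH2Cl2 (1:1), 0 °C
Reagents that add atoms: none
Why: Mild acid-catalysed methanolysis cleaves the unhindered primary triethylsilyl ether far faster than the secondary TBS ether or the tetrasubstituted dioxolane.

**Step 12**
Reactants: 16 (2E,6E,9S)-9-{[tert-butyl(dimethyl)silyl]oxy}-3,7-dimethyl-9-[(4R)-2,2,5,5-tetramethyl-1,3-dioxolan-4-yl]nona-2,6-dien-1-ol; 17 2,4,6-trihydroxybenzaldehyde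
Product: 18 4-{[(2E,6E,9S)-9-{[tert-butyl(dimethyl)silyl]oxy}-3,7-dimethyl-9-[(4R)-2,2,5,5-tetramethyl-1,3-dioxolan-4-yl]nona-2,6-dien-1-yl]oxy}-2,6-dihydroxybenzaldehyde
Conditions: 17 (2 equiv), PPh3, DIAD, THF, 0 → 25 °C
Reagents that add atoms: none
Why: Mitsunobu etherification, in which the non-chelated para hydroxyl is the most acidic and least hindered of the three phenols and attacks the primary allylic oxyphosphonium ion in an SN2 fashion with retention of the 2′E geometry, while the excess of the symmetric triphenol disfavours double alkylation.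

**Step 13**
Reactants: 18 4-{[(2E,6E,9S)-9-{[tert-butyl(dimethyl)silyl]oxy}-3,7-dimethyl-9-[(4R)-2,2,5,5-tetramethyl-1,3-dioxolan-4-yl]nona-2,6-dien-1-yl]oxy}-2,6-dihydroxybenzaldehyde; 19 ketenylidenetriphenylphosphorane
Product: 21 7-{[(2E,6E,9S)-9-{[tert-butyl(dimethyl)silyl]oxy}-3,7-dimethyl-9-[(4R)-2,2,5,5-tetramethyl-1,3-dioxolan-4-yl]nona-2,6-dien-1-yl]oxy}-5-hydroxy-2H-chromen-2-one, via ester ylide 20 (not isolated)
Conditions: 19 (1.05 equiv, added slowly), toluene, 110 °C
Reagents that add atoms: none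
Why: One of the two equivalent phenolic hydroxyls protonates the ylide carbon of Ph3P=C=C=O and the phenoxide adds to the ketene carbon, which forms O1–C2 and gives the aryl (triphenylphosphoranylidene)acetate 20. The stabilised ylide carbon then attacks the neighbouring formyl carbon in a 6-exo-trig intramolecular Wittig reaction, and collapse of the oxaphosphetane with loss of Ph3P=O forms C3=C4 and closes ring B; the closest known reaction type is the Bestmann coumarin synthesis from salicylaldehydes and ketenylidenetriphenylphosphorane. No stereocentre is created, and the new C3=C4 bond can only be cis because it lies inside the six-membered lactone. The step needs regioselectivity between the two ortho hydroxyls, and the mirror symmetry of the 4-alkoxy-2,6-dihydroxybenzaldehyde secures it, since either hydroxyl leads to the same product with OH at C5 and the chain ether at C7. Mono-addition is secured by using close to one equivalent of ylide, and chemoselectivity by the absence of free aliphatic hydroxyls (C9′ silylated, C10′ and C11′ in the dioxolane); 110 °C is well below the temperature at which the allyl aryl ether would undergo aromatic Claisen rearrangement.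

**Step 14**
Reactants: 21 7-{[(2E,6E,9S)-9-{[tert-butyl(dimethyl)silyl]oxy}-3,7-dimethyl-9-[(4R)-2,2,5,5-tetramethyl-1,3-dioxolan-4-yl]nona-2,6-dien-1-yl]oxy}-5-hydroxy-2H-chromen-2-one
Product: 22 5-hydroxy-7-{[(2E,6E,9S,10R)-9,10,11-trihydroxy-3,7,11-trimethyldodeca-2,6-dien-1-yl]oxy}-2H-chromen-2-one
Conditions: HCl (0.2 M) in MeOH, 0 → 25 °C
Reagents that add atoms: none
Why: Acid-catalysed methanolysis removes the silyl ether and transketalises the acetonide in one operation without touching a stereocentre, dilute acid at or below room temperature being chosen because the allylic aryl ether is the only other acid-sensitive bond.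

**Compound list**
1 | methyl 3,4-O-isopropylidene-L-threonate, i.e. methyl (2R)-2-[(4S)-2,2-dimethyl-1,3-dioxolan-4-yl]-2-hydroxyacetate | COC(=O)[C@H](O)[C@@H]1COC(C)(C)O1 | starting material
2 | (1R)-1-[(4S)-2,2-dimethyl-1,3-dioxolan-4-yl]-2-methylpropane-1,2-diol | CC1(C)OC[C@H](O1)[C@@H](O)C(C)(C)O | intermediate
3 | (4R)-4-[(4S)-2,2-dimethyl-1,3-dioxolan-4-yl]-2,2,5,5-tetramethyl-1,3-dioxolane | CC1(C)OC[C@H](O1)[C@H]2OC(C)(C)OC2(C)C | intermediate
4 | (1S)-1-[(4R)-2,2,5,5-tetramethyl-1,3-dioxolan-4-yl]ethane-1,2-diol | OC[C@H](O)[C@H]1OC(C)(C)OC1(C)C | intermediate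
5 | (2S)-2-hydroxy-2-[(4R)-2,2,5,5-tetramethyl-1,3-dioxolan-4-yl]ethyl 2,4,6-tri(propan-2-yl)benzenesulfonate (not isolated) | CC(C)c1cc(C(C)C)c(S(=O)(=O)OC[C@H](O)[C@H]2OC(C)(C)OC2(C)C)c(C(C)C)c1 | intermediate
6 | (4R)-2,2,5,5-tetramethyl-4-[(2S)-oxiran-2-yl]-1,3-dioxolane | C1O[C@@H]1[C@H]2OC(C)(C)OC2(C)C | intermediate
7 | (1S)-1-[(4R)-2,2,5,5-tetramethyl-1,3-dioxolan-4-yl]but-3-yn-1-ol | C#CC[C@H](O)[C@H]1OC(C)(C)OC1(C)C | intermediate
8 | tert-butyl(dimethyl){[(1S)-1-[(4R)-2,2,5,5-tetramethyl-1,3-dioxolan-4-yl]but-3-yn-1-yl]oxy}silane | C#CC[C@H](O[Si](C)(C)C(C)(C)C)[C@H]1OC(C)(C)OC1(C)C | intermediate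
9 | [(1E,4S)-4-{[tert-butyl(dimethyl)silyl]oxy}-2-methyl-4-[(4R)-2,2,5,5-tetramethyl-1,3-dioxolan-4-yl]but-1-en-1-yl]dimethylalumane (not isolated) | C[Al](C)/C=C(\C)C[C@H](O[Si](C)(C)C(C)(C)C)[C@H]1OC(C)(C)OC1(C)C | intermediate
10 | tert-butyl{[(1S,3E)-4-iodo-3-methyl-1-[(4R)-2,2,5,5-tetramethyl-1,3-dioxolan-4-yl]but-3-en-1-yl]oxy}dimethylsilane | I/C=C(\C)C[C@H](O[Si](C)(C)C(C)(C)C)[C@H]1OC(C)(C)OC1(C)C | intermediate
11 | (2E)-3-methylpent-2-en-4-yn-1-ol | C#C/C(C)=C/CO | starting material
12 | (2E)-3-methylpenta-2,4-dien-1-ol | C=C/C(C)=C/CO | intermediate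
13 | triethyl{[(2E)-3-methylpenta-2,4-dien-1-yl]oxy}silane | C=C/C(C)=C/CO[Si](CC)(CC)CC | intermediate
14 | 9-[(3E)-3-methyl-5-(triethylsilyloxy)pent-3-en-1-yl]-9-borabicyclo[3.3.1]nonane (not isolated) | CC[Si](CC)(CC)OC/C=C(\C)CCB1C2CCCC1CCC2 | intermediate
15 | tert-butyl{[(1S,3E,7E)-3,7-dimethyl-1-[(4R)-2,2,5,5-tetramethyl-1,3-dioxolan-4-yl]-9-(triethylsilyloxy)nona-3,7-dien-1-yl]oxy}dimethylsilane | CC[Si](CC)(CC)OC/C=C(\C)CC/C=C(\C)C[C@H](O[Si](C)(C)C(C)(C)C)[C@H]1OC(C)(C)OC1(C)C | intermediate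
16 | (2E,6E,9S)-9-{[tert-butyl(dimethyl)silyl]oxy}-3,7-dimethyl-9-[(4R)-2,2,5,5-tetramethyl-1,3-dioxolan-4-yl]nona-2,6-dien-1-ol | OC/C=C(\C)CC/C=C(\C)C[C@H](O[Si](C)(C)C(C)(C)C)[C@H]1OC(C)(C)OC1(C)C | intermediate
17 | 2,4,6-trihydroxybenzaldehyde | O=Cc1c(O)cc(O)cc1O | starting material
18 | 4-{[(2E,6E,9S)-9-{[tert-butyl(dimethyl)silyl]oxy}-3,7-dimethyl-9-[(4R)-2,2,5,5-tetramethyl-1,3-dioxolan-4-yl]nona-2,6-dien-1-yl]oxy}-2,6-dihydroxybenzaldehyde | C/C(=C\COc1cc(O)c(C=O)c(O)c1)CC/C=C(\C)C[C@H](O[Si](C)(C)C(C)(C)C)[C@H]1OC(C)(C)OC1(C)C | intermediate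
19 | ketenylidenetriphenylphosphorane (Bestmann ylide) | O=C=C=P(c1ccccc1)(c1ccccc1)c1ccccc1 | starting material
20 | 2-formyl-3-hydroxy-5-{[(2E,6E,9S)-9-{[tert-butyl(dimethyl)silyl]oxy}-3,7-dimethyl-9-[(4R)-2,2,5,5-tetramethyl-1,3-dioxolan-4-yl]nona-2,6-dien-1-yl]oxy}phenyl (triphenyl-λ5-phosphanylidene)acetate (not isolated) | C/C(=C\COc1cc(O)c(C=O)c(OC(=O)C=P(c2ccccc2)(c2ccccc2)c2ccccc2)c1)CC/C=C(\C)C[C@H](O[Si](C)(C)C(C)(C)C)[C@H]1OC(C)(C)OC1(C)C | intermediate
21 | 7-{[(2E,6E,9S)-9-{[tert-butyl(dimethyl)silyl]oxy}-3,7-dimethyl-9-[(4R)-2,2,5,5-tetramethyl-1,3-dioxolan-4-yl]nona-2,6-dien-1-yl]oxy}-5-hydroxy-2H-chromen-2-one | C/C(=C\COc1cc(O)c2ccc(=O)oc2c1)CC/C=C(\C)C[C@H](O[Si](C)(C)C(C)(C)C)[C@H]1OC(C)(C)OC1(C)C | intermediate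
22 | 5-hydroxy-7-{[(2E,6E,9S,10R)-9,10,11-trihydroxy-3,7,11-trimethyldodeca-2,6-dien-1-yl]oxy}-2H-chromen-2-one | C/C(=C\COc1cc(O)c2ccc(=O)oc2c1)CC/C=C(\C)C[C@H](O)[C@@H](O)C(C)(C)O | target

**Step count and risks**
Total step count: 14. Longest linear sequence: 12 steps (steps 1–7 and 10–14, from compound 1).

Steps most likely to fail:

1. Step 12. The etherification may not stop at the para oxygen: a second alkylation at an ortho hydroxyl, C-alkylation of the electron-rich ring or SN2′ capture of the allylic oxyphosphonium ion would consume the chain alcohol. The fallback sets out from 16. Appel bromination (CBr4, PPh3, CH2Cl2, 0 °C) should give the allylic bromide tert-butyl{[(1S,3E,7E)-9-bromo-3,7-dimethyl-1-[(4R)-2,2,5,5-tetramethyl-1,3-dioxolan-4-yl]nona-3,7-dien-1-yl]oxy}dimethylsilane F1. It is used at once in a Williamson alkylation of excess 17 with CsHCO3 in MeCN at 60 °C, where only the most acidic para hydroxyl is ionised. This should deliver 18, where the route is rejoined.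

2. Step 13. Addition of the chelated phenol to the cumulated ylide may be slow, so that the reagent is diverted to the free phenol of the product (double addition) or hydrolysed before ring closure is complete. The fallback sets out from 18 and builds the same ylide stepwise. One equivalent of bromoacetyl bromide with pyridine (CH2Cl2, −20 °C) should acylate one of the two equivalent hydroxyls to give the aryl bromoacetate F2. PPh3 in MeCN at 25 °C should convert it into the phosphonium bromide F3. Et3N then deprotonates the salt to the ester ylide 20, at which the route is rejoined and which closes to 21 by the same intramolecular Wittig reaction.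

3. Step 14. Acid-promoted ionisation of the allylic aryl ether (loss or allylic transposition of the side chain) may outrun cleavage of the hindered silyl ether and of the tetrasubstituted dioxolane. The fallback sets out from 16, in which the allylic oxygen carries hydrogen and no aryloxy leaving group. The same methanolic HCl should remove both protecting groups there and give the tetraol (2E,6E,9S,10R)-3,7,11-trimethyldodeca-2,6-diene-1,9,10,11-tetrol F4. Mitsunobu coupling with excess 17 should engage only the primary allylic hydroxyl, since the secondary hydroxyls next to C11′ react far more slowly and the tertiary one not at all, and give the unprotected aldehyde F5. One equivalent of 19 in THF at 65 °C should then add to the acidic phenol in preference to the hindered aliphatic hydroxyls. The resulting ester ylide F6 closes directly to the target 22, where the route ends without a final acid step.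

**Further compounds**
F1 | step 12 | tert-butyl{[(1S,3E,7E)-9-bromo-3,7-dimethyl-1-[(4R)-2,2,5,5-tetramethyl-1,3-dioxolan-4-yl]nona-3,7-dien-1-yl]oxy}dimethylsilane | BrC/C=C(\C)CC/C=C(\C)C[C@H](O[Si](C)(C)C(C)(C)C)[C@H]1OC(C)(C)OC1(C)C
F2 | step 13 | 2-formyl-3-hydroxy-5-{[(2E,6E,9S)-9-{[tert-butyl(dimethyl)silyl]oxy}-3,7-dimethyl-9-[(4R)-2,2,5,5-tetramethyl-1,3-dioxolan-4-yl]nona-2,6-dien-1-yl]oxy}phenyl bromoacetate | C/C(=C\COc1cc(O)c(C=O)c(OC(=O)CBr)c1)CC/C=C(\C)C[C@H](O[Si](C)(C)C(C)(C)C)[C@H]1OC(C)(C)OC1(C)C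
F3 | step 13 | {2-[2-formyl-3-hydroxy-5-{[(2E,6E,9S)-9-{[tert-butyl(dimethyl)silyl]oxy}-3,7-dimethyl-9-[(4R)-2,2,5,5-tetramethyl-1,3-dioxolan-4-yl]nona-2,6-dien-1-yl]oxy}phenoxy]-2-oxoethyl}triphenylphosphonium bromide | C/C(=C\COc1cc(O)c(C=O)c(OC(=O)C[P+](c2ccccc2)(c2ccccc2)c2ccccc2)c1)CC/C=C(\C)C[C@H](O[Si](C)(C)C(C)(C)C)[C@H]1OC(C)(C)OC1(C)C.[Br-]
F4 | step 14 | (2E,6E,9S,10R)-3,7,11-trimethyldodeca-2,6-diene-1,9,10,11-tetrol | OC/C=C(\C)CC/C=C(\C)C[C@H](O)[C@@H](O)C(C)(C)O
F5 | step 14 | 2,6-dihydroxy-4-{[(2E,6E,9S,10R)-9,10,11-trihydroxy-3,7,11-trimethyldodeca-2,6-dien-1-yl]oxy}benzaldehyde | C/C(=C\COc1cc(O)c(C=O)c(O)c1)CC/C=C(\C)C[C@H](O)[C@@H](O)C(C)(C)O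
F6 | step 14 | 2-formyl-3-hydroxy-5-{[(2E,6E,9S,10R)-9,10,11-trihydroxy-3,7,11-trimethyldodeca-2,6-dien-1-yl]oxy}phenyl (triphenyl-λ5-phosphanylidene)acetate | C/C(=C\COc1cc(O)c(C=O)c(OC(=O)C=P(c2ccccc2)(c2ccccc2)c2ccccc2)c1)CC/C=C(\C)C[C@H](O)[C@@H](O)C(C)(C)O
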